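## The problem

Compound 24 is the achiral flavone 5,7-dihydroxy-2-(3,5-dihydroxy-4-methoxyphenyl)-6,8-dimethoxy-4H-chromen-4-one. A 2-aryl-γ-pyranone (ring C) is fused through C4a–C8a to a benzene ring (ring A) that carries no hydrogen. There is no stereocentre, so the difficulty is regiochemical. Ring A bears oxygen on five neighbouring carbons (O1 on C8a, OMe on C8, OH on C7, OMe on C6, OH on C5), and its only carbon substituent, the C4 carbonyl, sits on C4a between C5 and C8a. Stepwise electrophilic oxygenation of a simpler phenol cannot be relied on to deliver this pattern, and the C7 hydroxyl must be told apart from the two methyl ethers that flank it. Ring B (hydroxyls at C3′ and C5′ around the C4′ methyl ether) has a pattern that can be bought. The free polyphenols and their electron-rich precursors oxidise easily to quinones, the aryl methyl ethers must survive every deprotection, and the squarate-derived cyclobutenones and the silyl ynol ether tolerate neither protic acid nor hot base. The opening feature is the run C8a–O, C8–OMe, C7–O, C6–OMe, C5–O ending at C4a. C8a with its oxygen can come from a ketene carbon, C8, C7 and C6 from the three alkoxylated carbons of a squarate-derived cyclobutenone, and C5–C4a from an oxygenated alkyne. Ring A is also symmetrical about the C4a···C7 axis until ring C closes, so the two oxygens next to C4a need not stay differentiated.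

## Retrosynthesis

**24 from 23.** The three benzyl–oxygen bonds (C7, C3′, C5′) are cut last. Benzyl is the one group that marks every oxygen destined to be a free hydroxyl while the methyl ethers stay, and one hydrogenolysis frees all three. The C5 hydroxyl of 23 is left unprotected because it is chelated to the C4 carbonyl.

**23 from 22, and 22 from 16 and 20.** The O1–C2 bond is cut (cyclodehydration of 1,3-diketone 22), then C2–C3 (acylation of the methyl ketone enolate of 16 by acid chloride 20). The neighbouring cut, acylation of ring A with a ring B arylpropynoyl chloride and 6-endo closure, would need a strong Lewis acid beside benzyl ethers and a longer ring B synthesis. Acid chloride 20 takes three routine steps from ester 17 through 18 and 19. The forward reaction must acylate on carbon in the presence of two phenoxides; because 22 is symmetrical, either phenol closes ring C to the same product.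

**16 from 14, and 14 from 13.** The C4–C4a bond is cut. In resorcinol 14 the only ring hydrogen lies between two hydroxyls and para to the benzyloxy group, so this carbon is a phloroglucinol-type nucleophile, and a Hoesch reaction with acetonitrile is enough. The silyl group of 13 is removed first, because a triisopropylsilyl ether next to C4a would shield it and because the hydroxyl/silyloxy distinction is not needed.

**13 from 5 and 8 (key disconnection).** Ring A is cut at C4a–C8a, C5–C6 and C8–C8a. This reduces a pentaoxygenated benzene to cyclobutenone 5 (C8a, C8, C7, C6 with their oxygens) and silyl ynol ether 8 (C5 with its oxygen, and C4a). Against stepwise oxygenation of an arene, the pattern is assembled in one thermal step, and the hydrogen is placed by the polarity of the partners. The forward reaction asks a cyclobutenone bearing three alkoxy groups to open, to be captured by the alkyne and to close again.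

**5 from 3 and 4, 3 from 2, 2 from 1.** The benzyl group is attached by exchange at C3 of trimethoxycyclobutenone 3. C3 is the only vinylogous ester carbon, so benzyl alcohol 4 can only enter at the future C7. Compound 3 comes from dimethyl squarate 1 by reduction of one carbonyl (to 2) and O-methylation. Capping the hydroxyl of 2 is also needed because a free 4-hydroxyl would trap the ketene as a butenolide.

**8 from 6.** The O–Si bond is cut to lithium ethynolate 7, which comes from ethyl dibromoacetate 6 by double bromine–lithium exchange and loss of ethoxide.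

## Roads not taken

Alternative 1: Ring C is cut at O1–C8a and C4–C4a. Fluoride (CsF) on 3,5-bis(benzyloxy)-4-methoxy-2-(trimethylsilyl)phenyl triflate A2 would give aryne A4. Aroylketene A5, set free by thermolysis of dioxinone A3, would add across it, the ketone oxygen to C8a and the aryl anion at C4a to the ketene carbon, giving flavone A1.
- Merits: ring C is formed and both halves are joined in one step, and the C5 alkoxy group steers the oxygen to the remote aryne carbon.
- Weak points: A1 has hydrogen at C8, so the C8 methoxy group needs a later halogenation and methoxylation. An aryne already carrying the C8 methoxy group is flanked by alkoxy groups on both sides and loses its bias; since ring A is not symmetrical across the C4a–C8a bond, the wrong orientation gives a constitutional isomer. A2 needs a multistep synthesis from a tetraoxygenated benzene, and fluoride-triggered aryne formation must be matched to the hot release of A5.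
- Comparison: this road is more convergent at the flavone stage and shorter after the coupling. The chosen plan needs three steps to build ring C, but it delivers all five ring A oxygens with one unambiguous orientation.

Alternative 2: Ring A is cut at C8–C8a, with C4a–C5 made earlier by adding a metalated 6-aryl-4-pyranone to a squarate. Heating cyclobutenone A7 in xylene would open it to a vinylketene, which closes by 6π electrocyclisation onto the pyranone C2=C3 bond and tautomerises to the 5,8-dihydroxyflavone A6.
- Merits: rings B and C are in place before ring A forms, the thermal ring expansion of 4-aryl-4-hydroxycyclobutenones is better precedented than the chosen key step, and the C8 hydroxyl of A6 could be methylated selectively beside the chelated C5 hydroxyl.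
- Weak points: A7 needs benzyloxy on the carbon next to the carbonyl and methoxy on the vinylogous ester carbon. That requires a mixed benzyl methyl squarate attacked at one of two nearly identical carbonyls, and the exchange used in the chosen plan would put benzyl on the wrong carbon (C6). A 3-metalated γ-pyranone is prone to ring opening, and an extra methylation is needed.
- Comparison: precedent for the ring-forming step and convergence favour this road. The chosen plan sets against it a regiochemically unambiguous placement of the C7 protecting group and the absence of a fragile pyranone anion.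

Alternative 3: Ring C is cut at C4a–C4, C4–C3 and O1–C2. Iodotriol A9, carbon monoxide and arylacetylene A10 would couple under PdCl2(PPh3)2 and CuI in Et2NH to an alkynyl ketone, and a flanking phenol would close ring C to flavone A8.
- Merits: this is the shortest and most convergent road. The symmetry of A9 makes either phenol give the same product, and ring A needs no protecting group.
- Weak points: A9 is an iodinated pentaoxygenated benzene with three free hydroxyls. It is oxidation-prone, it is slow in oxidative addition because the iodide is electron-rich and doubly ortho-substituted, and it must itself be made from a dimethoxyphloroglucinol that is not a simple article of commerce. Direct coupling without CO (leading to a benzofuran), 5-exo closure to an aurone and loss of iodine all compete. A10 needs one step more from 17 than acid chloride 20.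
- Comparison: after the arene is in hand this road is clearly shorter. Its hard part is the arene, which it takes for granted and which the chosen plan builds from dimethyl squarate.

Key step: step 5

Remark: 24 has no stereocentre. The stereocentres of 2, 3, 5, 10 and 12 are formed racemic and are erased in step 5, so no configuration needs control.

## Steps

Step 1
Reactants: 1 dimethyl squarate (3,4-dimethoxycyclobut-3-ene-1,2-dione)
Product: 2 4-hydroxy-2,3-dimethoxycyclobut-2-en-1-one (racemic)
Conditions: LiAlH(OtBu)3 (1.05 equiv), THF, −78 °C; pH 7 buffer, 0 °C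
Reagents that add atoms: none
Why: Hydride 1,2-reduction of one squarate carbonyl; the remaining carbonyl of the alkoxide is a deactivated vinylogous ester, so reduction stops, and a neutral work-up avoids the acid-induced rearrangement of 2.

Step 2
Reactants: 2 4-hydroxy-2,3-dimethoxycyclobut-2-en-1-one
Product: 3 2,3,4-trimethoxycyclobut-2-en-1-one (racemic)
Conditions: MeI (excess), Ag2O, MeCN, rt, dark
Reagents that add atoms: iodomethane, CI
Why: Purdie methylation of the secondary alcohol under neutral conditions, which spares the acid- and base-labile hydroxycyclobutenone; the methyl ether later becomes the C8 methoxy group and prevents the hydroxyl from trapping the ketene.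

Step 3
Reactants: 3 2,3,4-trimethoxycyclobut-2-en-1-one; 4 benzyl alcohol
Product: 5 3-(benzyloxy)-2,4-dimethoxycyclobut-2-en-1-one (racemic)
Conditions: BnOH (3 equiv), NaH (0.1 equiv), 5 Å MS, THF, 0 °C → rt
Reagents that add atoms: none
Why: Vinylogous transesterification by conjugate addition–elimination of benzyl oxide at C3, the only carbon β to the carbonyl; the C2 enol ether and C4 alkyl ether cannot react this way, and the sieves take up methanol to pull the equilibrium.

Step 4
Reactants: 6 ethyl dibromoacetate
Product: 8 triisopropylsilyloxyethyne, via lithium ethynolate 7 (not isolated)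
Conditions: t-BuLi (4 equiv), THF, −78 → 0 °C; iPr3SiCl, −78 °C → rt
Reagents that add atoms: chlorotriisopropylsilane, CC(C)[Si](Cl)(C(C)C)C(C)C
Why: Two bromine–lithium exchanges give the ester dianion, which expels lithium ethoxide to form the ynolate (the established route from α,α-dibromo esters), and the bulky silyl chloride silylates on oxygen to give the silyl ynol ether.

Step 5
Reactants: 5 3-(benzyloxy)-2,4-dimethoxycyclobut-2-en-1-one; 8 triisopropylsilyloxyethyne
Product: 13 3-(benzyloxy)-2,4-dimethoxy-5-(triisopropylsilyloxy)phenol, via vinylketene 9 (not isolated), via 4-vinylcyclobutenone 10 (not isolated), via dienylketene 11 (not isolated), via cyclohexa-2,4-dienone 12 (not isolated)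
Conditions: 8 (2 equiv), PhMe, 110 °C, sealed tube, Ar
Reagents that add atoms: none
Why: Heat opens 5 by conrotatory 4π electrocyclic cleavage of the C1–C4 bond to vinylketene 9, the C4 methoxy group turning outward as donor groups do. The hydrogen-bearing nucleophilic carbon of 8 attacks the electrophilic ketene carbon, so a regiospecific [2+2] cycloaddition forms C4a–C8a and C5–C6 and gives 10 with the silyloxy group on C3. A second 4π opening of 10, methoxy outward and alkenyl inward, should give the (3Z)-dienylketene 11, the geometry needed for closure. Ring A then closes by thermal disrotatory 6π electrocyclisation of 11 (ketene carbon onto the methoxy-bearing terminus, forming C8–C8a), and dienone 12 tautomerises to phenol 13. This is the Danheiser benzannulation of a cyclobutenone with a trialkylsilyloxyalkyne, applied to a cyclobutenone that carries three alkoxy groups. No stereocentre survives, since those of 5, 10 and 12 are lost on aromatisation. The one selectivity that matters, silyloxy meta and hydrogen ortho to the new hydroxyl, is fixed by the polarity of the ketene–ynol ether pair, and the order OMe, OBn, OMe follows from the connectivity of 5. Excess 8 is used so that the ketene is taken up by the alkyne and not by the product phenol.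

Step 6
Reactants: 13 3-(benzyloxy)-2,4-dimethoxy-5-(triisopropylsilyloxy)phenol
Product: 14 5-(benzyloxy)-4,6-dimethoxybenzene-1,3-diol
Conditions: Bu4NF (1.1 equiv), AcOH (1.1 equiv), THF, 0 °C, Ar
Reagents that add atoms: none
Why: Fluoride cleavage of the aryl silyl ether; the acetic acid buffer keeps the oxidation-prone phenoxide protonated, and the product is the symmetrical resorcinol with its single ring hydrogen unshielded.

Step 7
Reactants: 14 5-(benzyloxy)-4,6-dimethoxybenzene-1,3-diol
Product: 16 1-[4-(benzyloxy)-2,6-dihydroxy-3,5-dimethoxyphenyl]ethan-1-one, via ketiminium chloride 15 (not isolated)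
Conditions: MeCN, ZnCl2, HCl (g), Et2O, 0 °C → rt; then H2O, 90 °C
Reagents that add atoms: acetonitrile, CC#N; water, O
Why: Hoesch reaction: the nitrilium species attacks the only free ring carbon, which is activated by two ortho hydroxyls and the para benzyloxy group, and hydrolysis of the ketiminium salt gives the ketone without a Lewis acid strong enough to cleave the benzyl ether.

Step 8
Reactants: 17 methyl 3,5-dihydroxy-4-methoxybenzoate
Product: 18 methyl 3,5-bis(benzyloxy)-4-methoxybenzoate
Conditions: BnBr (2.3 equiv), K2CO3, DMF, 60 °C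
Reagents that add atoms: benzyl bromide, BrCc1ccccc1
Why: Williamson etherification of both phenols.

Step 9
Reactants: 18 methyl 3,5-bis(benzyloxy)-4-methoxybenzoate
Product: 19 3,5-bis(benzyloxy)-4-methoxybenzoic acid
Conditions: NaOH, THF–MeOH–H2O, 60 °C; then aq. HCl
Reagents that add atoms: sodium hydroxide, [Na+].[OH-]
Why: Saponification of the methyl ester; the aryl ethers are inert to base.

Step 10
Reactants: 19 3,5-bis(benzyloxy)-4-methoxybenzoic acid
Product: 20 3,5-bis(benzyloxy)-4-methoxybenzoyl chloride
Conditions: (COCl)2, DMF (cat.), CH2Cl2, 0 °C → rt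
Reagents that add atoms: oxalyl chloride, O=C(Cl)C(Cl)=O
Why: Acid chloride formation through the Vilsmeier-type chloroiminium catalyst; the crude chloride is used directly.

Step 11
Reactants: 16 1-[4-(benzyloxy)-2,6-dihydroxy-3,5-dimethoxyphenyl]ethan-1-one; 20 3,5-bis(benzyloxy)-4-methoxybenzoyl chloride
Product: 22 1-[4-(benzyloxy)-2,6-dihydroxy-3,5-dimethoxyphenyl]-3-[3,5-bis(benzyloxy)-4-methoxyphenyl]propane-1,3-dione, via trilithium salt 21 (not isolated)
Conditions: LiN(SiMe3)2 (4.5 equiv), THF, −78 → −10 °C; 20 (1.0 equiv), −78 °C → rt; aq. HCl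
Reagents that add atoms: none
Why: Claisen-type C-acylation of the ketone enolate within the lithium polyanion of an unprotected hydroxyacetophenone, in which the enolate carbon is the most nucleophilic site; the extra base absorbs the acidic diketone as it forms.

Step 12
Reactants: 22 1-[4-(benzyloxy)-2,6-dihydroxy-3,5-dimethoxyphenyl]-3-[3,5-bis(benzyloxy)-4-methoxyphenyl]propane-1,3-dione
Product: 23 7-(benzyloxy)-2-[3,5-bis(benzyloxy)-4-methoxyphenyl]-5-hydroxy-6,8-dimethoxy-4H-chromen-4-one
Conditions: TsOH·H2O (0.2 equiv), PhMe, 100 °C
Reagents that add atoms: none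
Why: Acid-catalysed cyclodehydration: a phenol oxygen adds to the ring B carbonyl and water is lost (O1–C2 bond, 6-membered ring C); the two phenols of 22 are equivalent, so only one flavone can form, and the other phenol stays as the chelated C5 hydroxyl.

Step 13
Reactants: 23 7-(benzyloxy)-2-[3,5-bis(benzyloxy)-4-methoxyphenyl]-5-hydroxy-6,8-dimethoxy-4H-chromen-4-one
Product: 24 5,7-dihydroxy-2-(3,5-dihydroxy-4-methoxyphenyl)-6,8-dimethoxy-4H-chromen-4-one
Conditions: H2 (1 atm), 10% Pd/C, EtOAc–MeOH, rt
Reagents that add atoms: none
Why: Hydrogenolysis of the three benzyl ethers; the methyl ethers are untouched and the C2=C3 bond, part of a vinylogous ester, is reduced much more slowly than the benzyl groups are cleaved.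

## Compound list

1 | dimethyl squarate (3,4-dimethoxycyclobut-3-ene-1,2-dione) | COC1=C(OC)C(=O)C1=O | starting material
2 | 4-hydroxy-2,3-dimethoxycyclobut-2-en-1-one (racemic) | COC1=C(OC)C(O)C1=O | intermediate
3 | 2,3,4-trimethoxycyclobut-2-en-1-one (racemic) | COC1=C(OC)C(OC)C1=O | intermediate
4 | benzyl alcohol | OCc1ccccc1 | starting material
5 | 3-(benzyloxy)-2,4-dimethoxycyclobut-2-en-1-one (racemic) | COC1=C(OCc2ccccc2)C(OC)C1=O | intermediate
6 | ethyl dibromoacetate | CCOC(=O)C(Br)Br | starting material
7 | lithium ethynolate (not isolated) | [Li+].[O-]C#C | intermediate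
8 | triisopropylsilyloxyethyne | C#CO[Si](C(C)C)(C(C)C)C(C)C | intermediate
9 | (3Z)-3-(benzyloxy)-2,4-dimethoxybuta-1,3-dien-1-one (vinylketene, not isolated) | O=C=C(OC)/C(OCc1ccccc1)=C/OC | intermediate
10 | 4-[(Z)-1-(benzyloxy)-2-methoxyethenyl]-4-methoxy-3-(triisopropylsilyloxy)cyclobut-2-en-1-one (racemic, not isolated) | O=C1C=C(O[Si](C(C)C)(C(C)C)C(C)C)C1(OC)/C(OCc1ccccc1)=C/OC | intermediate
11 | (3Z,5Z)-5-(benzyloxy)-4,6-dimethoxy-3-(triisopropylsilyloxy)hexa-1,3,5-trien-1-one (dienylketene, not isolated) | O=C=C/C(O[Si](C(C)C)(C(C)C)C(C)C)=C(OC)\C(OCc1ccccc1)=C\OC | intermediate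
12 | 5-(benzyloxy)-4,6-dimethoxy-3-(triisopropylsilyloxy)cyclohexa-2,4-dien-1-one (racemic, not isolated) | O=C1C=C(O[Si](C(C)C)(C(C)C)C(C)C)C(OC)=C(OCc2ccccc2)C1OC | intermediate
13 | 3-(benzyloxy)-2,4-dimethoxy-5-(triisopropylsilyloxy)phenol | COc1c(O)cc(O[Si](C(C)C)(C(C)C)C(C)C)c(OC)c1OCc2ccccc2 | intermediate
14 | 5-(benzyloxy)-4,6-dimethoxybenzene-1,3-diol | COc1c(O)cc(O)c(OC)c1OCc2ccccc2 | intermediate
15 | 1-[4-(benzyloxy)-2,6-dihydroxy-3,5-dimethoxyphenyl]ethan-1-iminium chloride (not isolated) | CC(=[NH2+])c1c(O)c(OC)c(OCc2ccccc2)c(OC)c1O.[Cl-] | intermediate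
16 | 1-[4-(benzyloxy)-2,6-dihydroxy-3,5-dimethoxyphenyl]ethan-1-one | CC(=O)c1c(O)c(OC)c(OCc2ccccc2)c(OC)c1O | intermediate
17 | methyl 3,5-dihydroxy-4-methoxybenzoate | COC(=O)c1cc(O)c(OC)c(O)c1 | starting material
18 | methyl 3,5-bis(benzyloxy)-4-methoxybenzoate | COC(=O)c1cc(OCc2ccccc2)c(OC)c(OCc2ccccc2)c1 | intermediate
19 | 3,5-bis(benzyloxy)-4-methoxybenzoic acid | OC(=O)c1cc(OCc2ccccc2)c(OC)c(OCc2ccccc2)c1 | intermediate
20 | 3,5-bis(benzyloxy)-4-methoxybenzoyl chloride | ClC(=O)c1cc(OCc2ccccc2)c(OC)c(OCc2ccccc2)c1 | intermediate
21 | trilithium salt of 16 (bis-phenoxide enolate, not isolated) | [Li+].[Li+].[Li+].C=C([O-])c1c([O-])c(OC)c(OCc2ccccc2)c(OC)c1[O-] | intermediate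
22 | 1-[4-(benzyloxy)-2,6-dihydroxy-3,5-dimethoxyphenyl]-3-[3,5-bis(benzyloxy)-4-methoxyphenyl]propane-1,3-dione | COc1c(OCc2ccccc2)cc(C(=O)CC(=O)c2c(O)c(OC)c(OCc3ccccc3)c(OC)c2O)cc1OCc1ccccc1 | intermediate
23 | 7-(benzyloxy)-2-[3,5-bis(benzyloxy)-4-methoxyphenyl]-5-hydroxy-6,8-dimethoxy-4H-chromen-4-one | COc1c(OCc2ccccc2)cc(-c2cc(=O)c3c(O)c(OC)c(OCc4ccccc4)c(OC)c3o2)cc1OCc1ccccc1 | intermediate
24 | 5,7-dihydroxy-2-(3,5-dihydroxy-4-methoxyphenyl)-6,8-dimethoxy-4H-chromen-4-one | COc1c(O)cc(-c2cc(=O)c3c(O)c(OC)c(O)c(OC)c3o2)cc1O | target

## Step count and least certain steps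

Total: 13 steps. Longest linear sequence: 9 steps (steps 1, 2, 3, 5, 6, 7, 11, 12, 13, from dimethyl squarate 1). Steps 4 and 8 to 10 are side branches.

**Step 5 (key step).** The vinylketene carries three donor groups and may be a poor electrophile, so capture by the ynol ether could lose out to ketene dimerisation or to acylation of the product phenol. The vinylogous ester cyclobutenone may also open only at temperatures where the silyl ynol ether decomposes. The fallback gives up the annulation for classical arene chemistry. It sets out from benzyl alcohol 4, which is joined to commercial 2,6-dimethoxyphenol by Mitsunobu etherification to give 2-(benzyloxy)-1,3-dimethoxybenzene F1. Two equivalents of N-bromosuccinimide brominate the two positions that are ortho to one methoxy group and para to the other, giving 3-(benzyloxy)-1,5-dibromo-2,4-dimethoxybenzene F2. Palladium-catalysed double hydroxylation (Pd2(dba)3, a bulky biarylphosphine, KOH, dioxane–water) returns to the route at resorcinol 14.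

**Step 4.** Deprotonation of the acidic α-hydrogen of 6 may compete with bromine–lithium exchange, and the unsubstituted ynolate may silylate on carbon to a silylketene; the product is also volatile. The fallback changes the two-carbon partner. It sets out from cyclobutenone 5, which is heated with commercial ethoxyethyne (alkoxyalkynes are established partners in this benzannulation) to give 3-(benzyloxy)-5-ethoxy-2,4-dimethoxyphenol F3. Hoesch acetylation at its only ring hydrogen gives 1-[4-(benzyloxy)-2-ethoxy-6-hydroxy-3,5-dimethoxyphenyl]ethan-1-one F4. Acylation with 20 as in step 11 gives 1-[4-(benzyloxy)-2-ethoxy-6-hydroxy-3,5-dimethoxyphenyl]-3-[3,5-bis(benzyloxy)-4-methoxyphenyl]propane-1,3-dione F5, and acid closes it to 7-(benzyloxy)-2-[3,5-bis(benzyloxy)-4-methoxyphenyl]-5-ethoxy-6,8-dimethoxy-4H-chromen-4-one F6. BCl3 in CH2Cl2 at low temperature then removes the peri ethyl group (chelation to the C4 carbonyl) together with the three benzyl groups, and the route is rejoined at 24.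

**Step 3.** Benzyl oxide may attack the ring carbonyl and cleave the strained ring instead of adding at C3, or the exchange may stop at equilibrium. The fallback replaces exchange by hydrolysis and alkylation. It sets out from 3, whose vinylogous ester is saponified with one equivalent of LiOH to 3-hydroxy-2,4-dimethoxycyclobut-2-en-1-one F7. This vinylogous acid has two identical tautomers, so Mitsunobu O-alkylation with benzyl alcohol 4 (PPh3, diisopropyl azodicarboxylate) can give only one enol ether, and the route is rejoined at 5.

**Step 7.** Attack of the nitrilium species on a phenol oxygen (imidate formation), slow C-attack at the doubly flanked carbon, or partial loss of the benzyl group under HCl and ZnCl2 could lower the efficiency. The fallback introduces the carbon as an aldehyde without acid. It sets out from 14, which is formylated ortho to its hydroxyls with MgCl2, Et3N and paraformaldehyde to 4-(benzyloxy)-2,6-dihydroxy-3,5-dimethoxybenzaldehyde F8. Excess MeMgBr gives 5-(benzyloxy)-2-(1-hydroxyethyl)-4,6-dimethoxybenzene-1,3-diol F9, and MnO2 oxidation of the benzylic alcohol rejoins the route at 16.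

**Step 11.** Acylation of a phenoxide oxygen instead of the enolate carbon, or double acylation, would divert the acid chloride. The fallback is the Baker–Venkataraman sequence. It sets out from 16, which is esterified on both phenols with 20 (pyridine, 4-dimethylaminopyridine) to 2-acetyl-5-(benzyloxy)-4,6-dimethoxy-1,3-phenylene bis[3,5-bis(benzyloxy)-4-methoxybenzoate] F10. KOH in pyridine moves one aroyl group from oxygen to the enolate carbon, giving 2-{3-[3,5-bis(benzyloxy)-4-methoxyphenyl]-3-oxopropanoyl}-5-(benzyloxy)-3-hydroxy-4,6-dimethoxyphenyl 3,5-bis(benzyloxy)-4-methoxybenzoate F11. Aqueous methanolic KOH cleaves the remaining aryl ester, and the route is rejoined at 22.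

## Further compounds

F1 | step 5 | 2-(benzyloxy)-1,3-dimethoxybenzene | COc1cccc(OC)c1OCc1ccccc1
F2 | step 5 | 3-(benzyloxy)-1,5-dibromo-2,4-dimethoxybenzene | COc1c(Br)cc(Br)c(OC)c1OCc1ccccc1
F3 | step 4 | 3-(benzyloxy)-5-ethoxy-2,4-dimethoxyphenol | CCOc1cc(O)c(OC)c(OCc2ccccc2)c1OC
F4 | step 4 | 1-[4-(benzyloxy)-2-ethoxy-6-hydroxy-3,5-dimethoxyphenyl]ethan-1-one | CCOc1c(C(C)=O)c(O)c(OC)c(OCc2ccccc2)c1OC
F5 | step 4 | 1-[4-(benzyloxy)-2-ethoxy-6-hydroxy-3,5-dimethoxyphenyl]-3-[3,5-bis(benzyloxy)-4-methoxyphenyl]propane-1,3-dione | CCOc1c(C(=O)CC(=O)c2cc(OCc3ccccc3)c(OC)c(OCc3ccccc3)c2)c(O)c(OC)c(OCc2ccccc2)c1OC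
F6 | step 4 | 7-(benzyloxy)-2-[3,5-bis(benzyloxy)-4-methoxyphenyl]-5-ethoxy-6,8-dimethoxy-4H-chromen-4-one | CCOc1c(OC)c(OCc2ccccc2)c(OC)c2oc(-c3cc(OCc4ccccc4)c(OC)c(OCc4ccccc4)c3)cc(=O)c12
F7 | step 3 | 3-hydroxy-2,4-dimethoxycyclobut-2-en-1-one (racemic) | COC1C(=O)C(OC)=C1O
F8 | step 7 | 4-(benzyloxy)-2,6-dihydroxy-3,5-dimethoxybenzaldehyde | O=Cc1c(O)c(OC)c(OCc2ccccc2)c(OC)c1O
F9 | step 7 | 5-(benzyloxy)-2-(1-hydroxyethyl)-4,6-dimethoxybenzene-1,3-diol (racemic) | CC(O)c1c(O)c(OC)c(OCc2ccccc2)c(OC)c1O
F10 | step 11 | 2-acetyl-5-(benzyloxy)-4,6-dimethoxy-1,3-phenylene bis[3,5-bis(benzyloxy)-4-methoxybenzoate] | CC(=O)c1c(OC(=O)c2cc(OCc3ccccc3)c(OC)c(OCc3ccccc3)c2)c(OC)c(OCc2ccccc2)c(OC)c1OC(=O)c1cc(OCc2ccccc2)c(OC)c(OCc2ccccc2)c1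
F11 | step 11 | 2-{3-[3,5-bis(benzyloxy)-4-methoxyphenyl]-3-oxopropanoyl}-5-(benzyloxy)-3-hydroxy-4,6-dimethoxyphenyl 3,5-bis(benzyloxy)-4-methoxybenzoate | O=C(CC(=O)c1cc(OCc2ccccc2)c(OC)c(OCc2ccccc2)c1)c1c(O)c(OC)c(OCc2ccccc2)c(OC)c1OC(=O)c1cc(OCc2ccccc2)c(OC)c(OCc2ccccc2)c1
A1 | alternative 1 | 5,7-bis(benzyloxy)-2-[3,5-bis(benzyloxy)-4-methoxyphenyl]-6-methoxy-4H-chromen-4-one | COc1c(OCc2ccccc2)cc3oc(-c4cc(OCc5ccccc5)c(OC)c(OCc5ccccc5)c4)cc(=O)c3c1OCc6ccccc6
A2 | alternative 1 | 3,5-bis(benzyloxy)-4-methoxy-2-(trimethylsilyl)phenyl trifluoromethanesulfonate | COc1c(OCc2ccccc2)cc(OS(=O)(=O)C(F)(F)F)c([Si](C)(C)C)c1OCc1ccccc1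
A3 | alternative 1 | 6-[3,5-bis(benzyloxy)-4-methoxyphenyl]-2,2-dimethyl-4H-1,3-dioxin-4-one | CC1(C)OC(=O)C=C(O1)c1cc(OCc2ccccc2)c(OC)c(OCc2ccccc2)c1
A4 | alternative 1 | 1,3-bis(benzyloxy)-2-methoxy-4,5-didehydrobenzene (aryne) | COC1=C(OCc2ccccc2)C#CC=C1OCc1ccccc1
A5 | alternative 1 | 3-[3,5-bis(benzyloxy)-4-methoxyphenyl]-3-oxoprop-1-en-1-one (aroylketene) | O=C=CC(=O)c1cc(OCc2ccccc2)c(OC)c(OCc2ccccc2)c1
A6 | alternative 2 | 7-(benzyloxy)-2-[3,5-bis(benzyloxy)-4-methoxyphenyl]-5,8-dihydroxy-6-methoxy-4H-chromen-4-one | COc1c(O)c2c(=O)cc(-c3cc(OCc4ccccc4)c(OC)c(OCc4ccccc4)c3)oc2c(O)c1OCc5ccccc5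
A7 | alternative 2 | 2-(benzyloxy)-4-{6-[3,5-bis(benzyloxy)-4-methoxyphenyl]-4-oxo-4H-pyran-3-yl}-4-hydroxy-3-methoxycyclobut-2-en-1-one (racemic) | COC1=C(OCc2ccccc2)C(=O)C1(O)c1coc(-c2cc(OCc3ccccc3)c(OC)c(OCc3ccccc3)c2)cc1=O
A8 | alternative 3 | 2-[3,5-bis(benzyloxy)-4-methoxyphenyl]-5,7-dihydroxy-6,8-dimethoxy-4H-chromen-4-one | COc1c(O)c(OC)c2oc(-c3cc(OCc4ccccc4)c(OC)c(OCc4ccccc4)c3)cc(=O)c2c1O
A9 | alternative 3 | 2-iodo-4,6-dimethoxybenzene-1,3,5-triol | COc1c(O)c(I)c(O)c(OC)c1O
A10 | alternative 3 | 1,3-bis(benzyloxy)-5-ethynyl-2-methoxybenzene | COc1c(OCc2ccccc2)cc(C#C)cc1OCc1ccccc1
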